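## Retrosynthetic overview

1. The dihydrofuran ring (the only ring formed) is closed last: acid-mediated 5-exo O-cyclisation of an o-hydroxyaryl benzylic alcohol (12) gives the trans-2,3 ring. The acrylic acid is attached just before by Heck coupling on an aryl bromide.
2. The C2–aryl bond comes from addition of a MOM-protected guaiacyl Grignard (from 9) to lactol 8, a masked α-aryl-β-hydroxy aldehyde.
3. Lactol 8 comes from ozonolysis of the propenyl group of phenol 7.
4. Key step: the C3a–C3 bond and the C3 stereocentre of 7 are made by aromatic Claisen [3,3] rearrangement of (S,E)-allylic aryl ether 6, with 1,3-chirality transfer.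
5. Ether 6 comes from 4-bromo-2-methoxyphenol and methyl (R)-lactate by Mitsunobu inversion, one-pot DIBAL/HWE, and DIBAL reduction.

Assumption: methyl (R)-lactate (methyl D-lactate, from fermentation D-lactic acid) counts as a cheap commercial chiral starting material. The target is the (2S,3R)-trans isomer.

## Route

**Step 1**
Reactants: 1, 4-bromo-2-methoxyphenol; 2, methyl (R)-lactate
Product: 3, methyl (S)-2-(4-bromo-2-methoxyphenoxy)propanoate
Conditions: PPh3, DIAD, THF, 0 °C → rt
Reagents that add atoms: none (both partners are numbered reactants)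
Why: Mitsunobu etherification of an acidic phenol with an α-hydroxy ester proceeds by clean SN2 inversion, turning the bought (R)-carbinol into the (S)-aryl ether.

**Step 2**
Reactants: 3; 4, triethyl phosphonoacetate
Product: 5, ethyl (S,E)-4-(4-bromo-2-methoxyphenoxy)pent-2-enoate
Conditions: DIBAL-H (1.05 equiv), CH2Cl2, −78 °C; then 4/NaH (pre-formed in THF), −78 °C → rt, one pot
Reagents that add atoms: triethyl phosphonoacetate (4), CCOC(=O)CP(=O)(OCC)OCC
Why: DIBAL stops at the chelated aluminium hemiacetal of the α-aryloxy ester, and in-situ Horner–Wadsworth–Emmons olefination gives the E-enoate without isolating the epimerisable α-aryloxy aldehyde, so the stereocentre is untouched.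

**Step 3**
Reactants: 5
Product: 6, (S,E)-4-(4-bromo-2-methoxyphenoxy)pent-2-en-1-ol
Conditions: DIBAL-H (2.5 equiv), CH2Cl2, −78 → 0 °C; Rochelle salt work-up
Reagents that add atoms: none
Why: DIBAL 1,2-reduction of an enoate gives the E-allylic alcohol, and the aryl bromide, aryl ether and stereocentre are inert.

**Step 4 (key step)**
Reactants: 6
Product: 7, (R,E)-2-(5-bromo-2-hydroxy-3-methoxyphenyl)pent-3-en-1-ol
Conditions: degassed PhNEt2, 170 °C, sealed tube, Ar
Reagents that add atoms: none
Why: The aromatic Claisen rearrangement goes to the only free ortho position through a chair transition state with the methyl group pseudo-equatorial; the suprafacial shift transfers the (S)-C–O stereocentre of the E-ether to the new benzylic (R)-C–C stereocentre and leaves an E-propenyl group.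

**Step 5**
Reactants: 7
Product: 8, (3R)-5-bromo-3-(hydroxymethyl)-7-methoxy-2,3-dihydro-1-benzofuran-2-ol (anomeric mixture; lactol of (R)-2-(5-bromo-2-hydroxy-3-methoxyphenyl)-3-hydroxypropanal)
Conditions: O3, CH2Cl2/MeOH, NaHCO3, −78 °C (Sudan Red 7B end-point); then Me2S, −78 °C → rt; used crude
Reagents that add atoms: ozone, [O-][O+]=O (one O retained)
Why: Ozonolysis cleaves the only alkene (acetaldehyde is lost), and the o-hydroxyaryl acetaldehyde closes to a five-membered lactol that masks the α-aryl aldehyde, so the C3 stereocentre is not touched under these neutral conditions.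

**Step 6**
Reactants: 1, 4-bromo-2-methoxyphenol
Product: 9, 4-bromo-2-methoxy-1-(methoxymethoxy)benzene
Conditions: MOMCl, iPr2NEt, CH2Cl2, 0 °C → rt
Reagents that add atoms: chloromethyl methyl ether (MOMCl), COCCl
Why: Standard O-alkylation gives an acetal that survives Grignard formation and Heck conditions and is removed by the acid used in the last step.

**Step 7**
Reactants: 8; 9
Product: 10, (2R)-2-(5-bromo-2-hydroxy-3-methoxyphenyl)-1-[3-methoxy-4-(methoxymethoxy)phenyl]propane-1,3-diol (mixture of C1 epimers)
Conditions: 9, Mg, THF (→ ArMgBr, 3.5 equiv); add to 8, THF, −40 → 0 °C; sat. NH4Cl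
Reagents that add atoms: none (the aryl group comes from 9)
Why: Grignard addition to the lactol goes through its open-chain aldehyde after deprotonation of the two OH groups; addition to the aldehyde outpaces enolisation at low temperature so C2 stays (R), the aryl bromide of 8 does not exchange, and the new carbinol configuration is irrelevant because it is ionised in step 9.

**Step 8**
Reactants: 10; 11, acrylic acid
Product: 12, (E)-3-{3-[(2R)-1,3-dihydroxy-1-[3-methoxy-4-(methoxymethoxy)phenyl]propan-2-yl]-4-hydroxy-5-methoxyphenyl}prop-2-enoic acid (C1 epimers)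
Conditions: Pd(OAc)2 (5 mol %), P(o-tol)3 (15 mol %), Et3N, DMF, 100 °C; work-up at pH 3–4 (citric acid)
Reagents that add atoms: acrylic acid (11), C=CC(=O)O
Why: Mizoroki–Heck coupling of the aryl bromide (bromophenols are competent with P(o-tol)3) gives the E-cinnamic acid by syn insertion and syn β-hydride elimination; the alcohols, the MOM group and the stereocentre are not affected by Et3N/Pd.

**Step 9**
Reactants: 12
Product: 13, (E)-3-[(2S,3R)-2-(4-hydroxy-3-methoxyphenyl)-3-(hydroxymethyl)-7-methoxy-2,3-dihydro-1-benzofuran-5-yl]prop-2-enoic acid (target)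
Conditions: 2 M aq. HCl/THF (1:3), 45 °C
Reagents that add atoms: none
Why: Acid removes the MOM acetal and ionises the p-oxygenated benzylic alcohol to a quinone-methide-type cation that is trapped 5-exo by the ortho phenol; because this C2–O bond forms reversibly, the ring settles as the more stable trans isomer, so the (3R) centre fixes C2 as (S) whatever the carbinol configuration in 12.

## Compound list

1 | 4-bromo-2-methoxyphenol | COc1cc(Br)ccc1O | starting material
2 | methyl (R)-lactate | C[C@@H](O)C(=O)OC | starting material
3 | methyl (S)-2-(4-bromo-2-methoxyphenoxy)propanoate | C[C@H](Oc1ccc(Br)cc1OC)C(=O)OC | intermediate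
4 | triethyl phosphonoacetate | CCOC(=O)CP(=O)(OCC)OCC | starting material
5 | ethyl (S,E)-4-(4-bromo-2-methoxyphenoxy)pent-2-enoate | C[C@H](Oc1ccc(Br)cc1OC)/C=C/C(=O)OCC | intermediate
6 | (S,E)-4-(4-bromo-2-methoxyphenoxy)pent-2-en-1-ol | C[C@H](Oc1ccc(Br)cc1OC)/C=C/CO | intermediate
7 | (R,E)-2-(5-bromo-2-hydroxy-3-methoxyphenyl)pent-3-en-1-ol | C/C=C/[C@@H](CO)c1cc(Br)cc(OC)c1O | intermediate
8 | (3R)-5-bromo-3-(hydroxymethyl)-7-methoxy-2,3-dihydro-1-benzofuran-2-ol (anomers) | OC1Oc2c(OC)cc(Br)cc2[C@@H]1CO | intermediate
9 | 4-bromo-2-methoxy-1-(methoxymethoxy)benzene | COCOc1ccc(Br)cc1OC | intermediate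
10 | (2R)-2-(5-bromo-2-hydroxy-3-methoxyphenyl)-1-[3-methoxy-4-(methoxymethoxy)phenyl]propane-1,3-diol (C1 epimers) | OC(c1ccc(OCOC)c(OC)c1)[C@@H](CO)c1cc(Br)cc(OC)c1O | intermediate
11 | acrylic acid | C=CC(=O)O | starting material
12 | (E)-3-{3-[(2R)-1,3-dihydroxy-1-[3-methoxy-4-(methoxymethoxy)phenyl]propan-2-yl]-4-hydroxy-5-methoxyphenyl}prop-2-enoic acid (C1 epimers) | OC(c1ccc(OCOC)c(OC)c1)[C@@H](CO)c1cc(/C=C/C(=O)O)cc(OC)c1O | intermediate
13 | (E)-3-[(2S,3R)-2-(4-hydroxy-3-methoxyphenyl)-3-(hydroxymethyl)-7-methoxy-2,3-dihydro-1-benzofuran-5-yl]prop-2-enoic acid | COc1cc([C@H]2Oc3c(OC)cc(/C=C/C(=O)O)cc3[C@@H]2CO)ccc1O | target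

## Step count and risks

Total steps: 9. Longest linear sequence: 8 (steps 1–5, 7, 8, 9); step 6 is a one-step branch from starting material 1.

Steps most likely to fail:

1. **Step 4 (Claisen).** Risks are incomplete chirality transfer, abnormal-Claisen scrambling of the side chain, or elimination to diene plus phenol 1. Fallback: make the same C–C bond intermolecularly by Cu-catalysed anti-SN2' arylation of the O-silylated, lactate-derived (E)-allylic picolinate or phosphate with an ortho-magnesiated MOM ether of the A-ring phenol. The A ring would then be carried as a vanillin acetal instead of the bromide, with the acrylic acid introduced at the end by Knoevenagel–Doebner condensation.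
2. **Step 5 (ozonolysis of a free guaiacol-type phenol).** Risks are over-oxidation of the arene and dehydration of lactol 8 to an achiral benzofuran. Fallback: bis-silylate 7 (phenol and primary alcohol) first, so that cleavage (OsO4/NMO then NaIO4, or O3) gives a discrete, non-phenolic aldehyde that cannot aromatise; the silyl groups are removed with fluoride before step 9.
3. **Step 7 (Grignard addition to an enolisable β-hydroxy-α-aryl aldehyde equivalent).** Risks are epimerisation at C3 or retro-aldol loss of formaldehyde under strongly basic conditions. Fallback: a non-basic aryl transfer, namely Nozaki–Hiyama–Kishi coupling of the iodo analogue of 9 (CrCl2, catalytic NiCl2, DMF) with the aldehyde/lactol, which adds without enolisation and reacts with the aryl iodide in preference to the aryl bromide of 8.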